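**Retrosynthetic overview**

- Target 17 ⇐ O-methylation of phenol 16 ⇐ dibromination of phenol 14 at C2 and C4 of ring A (ortho and para to the C1 hydroxyl) ⇐ O-demethylation of 12.
- 12 ⇐ Diels–Alder addition and loss of CO2 between 3,5-dibromo-2-pyrone 10 and the ethynyl ether 7 of guaiacol; the bonds cut are C1'–C2' and C5'–C6' of ring B.
- Feature used: in ring B the run C2'(Br)–C3'(H)–C4'(Br)–C5'(H) maps onto C3–C6 of 10, and the remaining C1'(O)–C6'(H) pair is the triple bond of an aryl ethynyl ether.
- 7 ⇐ guaiacol 1 + trichloroethylene 2 (dichlorovinyl ether 4, then n-BuLi); 10 ⇐ coumalic acid 8 (NBS).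
- Ring order: ring A is bought as guaiacol, ring B is the only ring built (step 4), and the ring A bromines are placed last.

Key step: step 4

Remark: the target has no stereocentre. Ring A is the methoxy ring (C1 OMe, C2 Br, C4 Br, C6 O-aryl) and ring B is the 2,4-dibromophenoxy ring (C1' O, C2' Br, C4' Br).

**Route**

Step 1
Reactants: 1 guaiacol (2-methoxyphenol); 2 trichloroethylene
Product: 4 1-{[(E)-1,2-dichloroethenyl]oxy}-2-methoxybenzene, via dichloroacetylene 3 (not isolated)
Conditions: K2CO3 (2 equiv), 2 (1.5 equiv), DMF, 70 °C
Reagents that add atoms: none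
Why: Base-induced dehydrochlorination of 2 should give dichloroacetylene, to which the phenoxide adds in anti fashion (nucleophilic addition to a haloalkyne), the standard entry to aryl (E)-1,2-dichlorovinyl ethers; the alkene geometry is lost in step 2.

Step 2
Reactants: 4 1-{[(E)-1,2-dichloroethenyl]oxy}-2-methoxybenzene
Product: 7 1-(ethynyloxy)-2-methoxybenzene, via chloroalkynyl ether 5 (not isolated), via lithium aryloxyacetylide 6 (not isolated)
Conditions: n-BuLi (2.2 equiv), Et2O, −78 → −40 °C; H2O, −78 °C; cold work-up, solvent exchanged to PhMe without taking to dryness, used at once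
Reagents that add atoms: none
Why: Vinyl deprotonation and β-elimination of LiCl should give the chloroalkyne, lithium–chlorine exchange the acetylide and protonation the terminal ynol ether (dichlorovinyl ether route to ynol ethers); at −78 °C the anisole ring is not ortho-lithiated, and ring A carries no bromine at this stage that could exchange.

Step 3
Reactants: 8 coumalic acid (2-oxo-2H-pyran-5-carboxylic acid)
Product: 10 3,5-dibromo-2H-pyran-2-one, via 5-bromo-2H-pyran-2-one 9 (not isolated)
Conditions: NBS (2.5 equiv), LiOAc (1.2 equiv), MeCN–H2O (9:1), rt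
Reagents that add atoms: N-bromosuccinimide O=C1CCC(=O)N1Br
Why: Hunsdiecker-type ipso-bromodecarboxylation of the carboxylate at C5 followed by electrophilic bromination at the nucleophilic C3 is the established one-flask preparation of this pyrone.

Step 4
Reactants: 10 3,5-dibromo-2H-pyran-2-one; 7 1-(ethynyloxy)-2-methoxybenzene
Product: 12 2,4-dibromo-1-(2-methoxyphenoxy)benzene, via bridged bicyclic lactone 11 (not isolated)
Conditions: PhMe, 80 °C, 7 (1.5–2 equiv) added over several hours, BHT (cat.); CO2 lost in situ (100 °C only if 11 persists)
Reagents that add atoms: none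
Why: The ynol ether 7 is a donor alkyne with its largest HOMO coefficient on the terminal CH carbon, and the dienoate of 10 is most electrophilic at C6, so an asynchronous inverse-electron-demand Diels–Alder reaction should join the CH carbon to C6 and the oxygen-bearing carbon to C3, giving the 2-oxabicyclo[2.2.2]octadienone 11. The closest known reaction type is the cycloaddition of 2-pyrones with alkynes followed by retro-Diels–Alder loss of CO2, together with the known donor-carbon-to-C3 orientation when enol ethers add to 10; aryl ethynyl ethers are close analogues of those partners. Ring B is closed by intermolecular [4+2] cycloaddition (two new C–C bonds, C1'–C2' and C5'–C6', six-membered carbocycle), and cycloreversion of the lactone bridge of 11 then makes it aromatic. The two bridgehead stereocentres of 11 are tied to each other by the bicycle, form as a racemate and vanish with the CO2, so no stereocentre needs control. The one selectivity needed is the orientation (ether oxygen next to the C3 bromine and not next to C6–H), which the opposed polarisation of the two partners secures; because the dienophile is an alkyne, aromatisation involves no elimination that could expel the aryloxy group. Slow addition of 7 at the lowest temperature that sustains turnover should keep its self-oligomerisation behind the cycloaddition.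

Step 5
Reactants: 12 2,4-dibromo-1-(2-methoxyphenoxy)benzene
Product: 14 2-(2,4-dibromophenoxy)phenol, via aryloxydibromoborane 13 (not isolated)
Conditions: BBr3 (1.5 equiv), CH2Cl2, −78 → 0 °C; then H2O
Reagents that add atoms: none
Why: Lewis-acid cleavage of an aryl methyl ether (BBr3 demethylation) should free the C1 phenol; the diaryl ether and the aryl bromides are inert to it.

Step 6
Reactants: 14 2-(2,4-dibromophenoxy)phenol
Product: 16 2,4-dibromo-6-(2,4-dibromophenoxy)phenol, via para-monobromophenol 15 (not isolated)
Conditions: Br2 (2.05 equiv), AcOH–CH2Cl2, 0 °C → rt; aq Na2S2O3 work-up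
Reagents that add atoms: bromine BrBr
Why: Electrophilic aromatic bromination is steered by the free hydroxyl to its para position (C4) and its only open ortho position (C2); the aryloxy group is a weaker director and ring B is deactivated by its two bromines, so two equivalents should stop at 16.

Step 7
Reactants: 16 2,4-dibromo-6-(2,4-dibromophenoxy)phenol
Product: 17 1,5-dibromo-3-(2,4-dibromophenoxy)-2-methoxybenzene (target)
Conditions: MeI (1.5 equiv), K2CO3, acetone, 50 °C
Reagents that add atoms: iodomethane CI
Why: Williamson O-methylation of the acidic dibromophenol should restore the C1 methyl ether without touching any other group.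

**Compound list**

1 | guaiacol (2-methoxyphenol) | COc1ccccc1O | starting material
2 | trichloroethylene | ClC=C(Cl)Cl | starting material
3 | dichloroacetylene | ClC#CCl | intermediate
4 | 1-{[(E)-1,2-dichloroethenyl]oxy}-2-methoxybenzene | COc1ccccc1O/C(Cl)=C\Cl | intermediate
5 | 1-[(chloroethynyl)oxy]-2-methoxybenzene | COc1ccccc1OC#CCl | intermediate
6 | lithium (2-methoxyphenoxy)acetylide | COc1ccccc1OC#C[Li] | intermediate
7 | 1-(ethynyloxy)-2-methoxybenzene | COc1ccccc1OC#C | intermediate
8 | coumalic acid (2-oxo-2H-pyran-5-carboxylic acid) | O=C(O)c1ccc(=O)oc1 | starting material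
9 | 5-bromo-2H-pyran-2-one | O=c1ccc(Br)co1 | intermediate
10 | 3,5-dibromo-2H-pyran-2-one | O=c1occ(Br)cc1Br | intermediate
11 | 4,7-dibromo-5-(2-methoxyphenoxy)-2-oxabicyclo[2.2.2]octa-5,7-dien-3-one (racemic, one enantiomer drawn) | O=C1O[C@H]2C=C(Oc3ccccc3OC)[C@]1(Br)C=C2Br | intermediate
12 | 2,4-dibromo-1-(2-methoxyphenoxy)benzene | COc1ccccc1Oc1ccc(Br)cc1Br | intermediate
13 | dibromo[2-(2,4-dibromophenoxy)phenoxy]borane | BrB(Br)Oc1ccccc1Oc1ccc(Br)cc1Br | intermediate
14 | 2-(2,4-dibromophenoxy)phenol | Oc1ccccc1Oc1ccc(Br)cc1Br | intermediate
15 | 4-bromo-2-(2,4-dibromophenoxy)phenol | Oc1ccc(Br)cc1Oc1ccc(Br)cc1Br | intermediate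
16 | 2,4-dibromo-6-(2,4-dibromophenoxy)phenol | Oc1c(Br)cc(Br)cc1Oc1ccc(Br)cc1Br | intermediate
17 | 1,5-dibromo-3-(2,4-dibromophenoxy)-2-methoxybenzene | COc1c(Br)cc(Br)cc1Oc1ccc(Br)cc1Br | target

**Count**

Total steps: 7. Longest linear sequence: 6 steps (steps 1, 2, 4, 5, 6, 7); step 3 is the one-step side branch to the pyrone.

**Steps most likely to fail**

1. Step 4. The ynol ether may be used up by self-oligomerisation before it adds to the pyrone, or the two partners may join in the reverse orientation (oxygen-bearing carbon to C6), which would lead to the 3,5-dibromophenyl ether. The fallback sets out from 1 and comes back at 12 by diaryliodonium O-arylation instead of cycloaddition. 1,3-Dibromobenzene would be treated with iodyl sulfate (from I2 and KIO3 in H2SO4) and then aqueous NaCl to give bis(2,4-dibromophenyl)iodonium chloride F1, attack occurring at C4 of the arene, ortho and para to its bromines. Heating 1 with F1 and NaOH in H2O–dioxane should transfer one 2,4-dibromophenyl group to the phenoxide oxygen and give 12.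

2. Step 2. The terminal ynol ether may be lost through oligomerisation or hydration during work-up and solvent exchange, and butyllithium may add to the chloroalkyne instead of exchanging with it. The fallback sets out from 4 and comes back at 12, carrying the alkyne in a silyl-capped, storable form. The lithium acetylide 6 generated as in step 2 would be quenched with Me3SiCl instead of water to give [(2-methoxyphenoxy)ethynyl]trimethylsilane F2. Heating F2 with 10 in PhMe (100–110 °C) should pass through the silylated bridged lactone F3 (not isolated), the oxygen-bearing carbon again bonding to C3 and the silyl-bearing carbon to the unsubstituted C6, and after loss of CO2 give [3,5-dibromo-2-(2-methoxyphenoxy)phenyl]trimethylsilane F4. Ipso-protodesilylation of F4 with CF3CO2H in CH2Cl2, assisted by the ortho ether oxygen, should then give 12.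

3. Step 1. Dichloroacetylene is volatile and may escape from the warm mixture, and a second phenoxide may add to the dichlorovinyl ether, so conversion to 4 may stall. The fallback sets out from 1 and comes back at 7 by the classical vinyl ether route to aryloxyacetylenes.
   - 1 with excess 1,2-dibromoethane and K2CO3 in MeCN at reflux should give 1-(2-bromoethoxy)-2-methoxybenzene F5.
   - t-BuOK in DMSO should eliminate HBr to give 1-(ethenyloxy)-2-methoxybenzene F6.
   - Br2 in CH2Cl2 at −78 °C should add across the enol ether to give 1-(1,2-dibromoethoxy)-2-methoxybenzene F7.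
   - Warming F7 with N,N-diethylaniline should remove HBr to give 1-{[(Z)-2-bromoethenyl]oxy}-2-methoxybenzene F8.
   - LiN(i-Pr)2 (2.2 equiv, THF, −78 °C) should take F8 through to the lithium acetylide 6, and water then gives 7.

**Further compounds**

F1 | step 4 | bis(2,4-dibromophenyl)iodonium chloride | [Cl-].Brc1ccc([I+]c2ccc(Br)cc2Br)c(Br)c1
F2 | step 2 | [(2-methoxyphenoxy)ethynyl]trimethylsilane | COc1ccccc1OC#C[Si](C)(C)C
F3 | step 2 | 4,7-dibromo-5-(2-methoxyphenoxy)-6-(trimethylsilyl)-2-oxabicyclo[2.2.2]octa-5,7-dien-3-one (racemic, one enantiomer drawn) | O=C1O[C@H]2C([Si](C)(C)C)=C(Oc3ccccc3OC)[C@]1(Br)C=C2Br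
F4 | step 2 | [3,5-dibromo-2-(2-methoxyphenoxy)phenyl]trimethylsilane | COc1ccccc1Oc1c(Br)cc(Br)cc1[Si](C)(C)C
F5 | step 1 | 1-(2-bromoethoxy)-2-methoxybenzene | COc1ccccc1OCCBr
F6 | step 1 | 1-(ethenyloxy)-2-methoxybenzene | COc1ccccc1OC=C
F7 | step 1 | 1-(1,2-dibromoethoxy)-2-methoxybenzene (racemic) | COc1ccccc1OC(Br)CBr
F8 | step 1 | 1-{[(Z)-2-bromoethenyl]oxy}-2-methoxybenzene | COc1ccccc1O/C=C\Br
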